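**Retrosynthetic overview**

1. Target ← silyl removal, α-protonation at C9 of a C11 dienol ether (gives C9–H and C7=C8), and formylation of the C9 enol triflate of a ring B β-keto ester (C9=O, C8–CO2Me).
2. Ring A pattern ← 3β-Cl by invertive chlorination of a 3α-boronate, made by conjugate borylation of the C1 enone that Wharton transposition of the C3 ketone provides; 1α-OH by hydride reduction.
3. C4 (quaternary), C5 and the side chain ← dissolving-metal reductive alkylation of the C3 enone with the C13–C15 iodide (C15 from a Shi epoxidation).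
4. Ring B ← one-carbon ring expansion of the C9 cyclopentanone of a 4,7a-dimethyl Hajos–Parrish ketone with methyl diazoacetate. The route rests on this feature of ring B: the ester-bearing C8 sits between the methylene C7 and C9, and C9 is bonded to the quaternary C10, which is what insertion of CH(CO2Me) into the C9–C7 bond of a hydrindanone leaves.
5. Ring order: ring A is closed first by amino-acid-catalysed aldol annulation onto the five-membered dione; ring B is then made from the five-membered ring by expansion.

Key step: step 4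

Remark: locants follow the target (ring A C1–C5/C10; ring B C5–C10; C11 formyl; C12 ester; chain C13–C15); β is the face of the C10 methyl and α the opposite face; the β-keto esters 7, 15 and 27 are keto–enol mixtures, so C8 is drawn as one epimer and is assumed to be of no consequence until it is removed in step 20.

**Route**

Step 1
Reactants: 1 2-methylcyclopentane-1,3-dione; 2 ethyl vinyl ketone
Product: 3 2-methyl-2-(3-oxopentyl)cyclopentane-1,3-dione
Conditions: H2O, AcOH (cat.), 70 °C
Reagents that add atoms: none
Why: Michael addition of the acidic cyclic 1,3-dione to the enone gives the 2,2-disubstituted dione, whose quaternary carbon is still prochiral.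

Step 2
Reactants: 3 2-methyl-2-(3-oxopentyl)cyclopentane-1,3-dione
Product: 4 (7aS)-4,7a-dimethyl-2,3,7,7a-tetrahydro-1H-indene-1,5(6H)-dione
Conditions: L-phenylalanine (1.0 equiv), 1 M HClO4 (0.5 equiv), MeCN, reflux; recrystallisation
Reagents that add atoms: none
Why: Hajos–Parrish–Eder–Sauer–Wiechert reaction, in which the enamine of the ethyl ketone with the L-amino acid attacks one of the two enantiotopic ring carbonyls under direction by the carboxylic acid, which should set the quaternary carbon (C10) as S before dehydration to the enone closes ring A.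

Step 3
Reactants: 5 glycine methyl ester hydrochloride
Product: 6 methyl diazoacetate
Conditions: NaNO2, H2SO4 (cat.), CH2Cl2/H2O, −5 °C; used as a dried CH2Cl2 solution
Reagents that add atoms: sodium nitrite [Na+].[O-]N=O
Why: Diazotisation of an α-amino ester, in which the diazonium ion loses its acidic α-proton to give the stabilised diazo ester.

Step 4
Reactants: 4 (7aS)-4,7a-dimethyl-2,3,7,7a-tetrahydro-1H-indene-1,5(6H)-dione; 6 methyl diazoacetate
Product: 7 methyl (8aS)-5,8a-dimethyl-1,6-dioxo-1,2,3,4,6,7,8,8a-octahydronaphthalene-2-carboxylate (C3 enone; C9 ketone; 8-CO2Me)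
Conditions: BF3·OEt2 (1.5 equiv), CH2Cl2, 0 °C → rt
Reagents that add atoms: none
Why: BF3 activates the saturated C9 cyclopentanone, which is far more electrophilic than the vinylogous C3 enone carbonyl; the nucleophilic diazo carbon adds to it, and loss of N2 from the resulting β-oxido diazonium ion is coupled to a 1,2-shift of the ring bond that lies anti to the leaving group. The closest known reaction type is the Lewis-acid-promoted diazoacetate homologation of cycloalkanones (Tiffeneau–Demjanov-type ring expansion), which is well precedented for α-substituted cycloalkanones. Ring B is closed by one-carbon ring expansion of the five-membered ring through this 1,2-alkyl shift (new bonds C8–C9 and C7–C8), not by a cyclisation. The one new stereocentre, C8, lies between ketone and ester, equilibrates through the enol and is not a controlled centre, while C10 is untouched. The step needs C7 to migrate and not C10: the bulky ester-bearing diazonium carbon should add so that the less substituted C9–C7 bond is aligned with the departing N2, and migration of the methylene is the normal outcome for α-quaternary ketones. Over-homologation should be held back because the product is withdrawn as its BF3-chelated enol.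

Step 5
Reactants: 8 5-bromo-2-methylpent-2-ene
Product: 9 (R)-3-(2-bromoethyl)-2,2-dimethyloxirane
Conditions: D-fructose-derived Shi ketone (0.3 equiv), KHSO5 (as 2KHSO5·KHSO4·K2SO4), K2CO3, Bu4NHSO4, MeCN/CH2(OMe)2/aq. Na2B4O7 buffer, 0 °C
Reagents that add atoms: potassium peroxymonosulfate [K+].OOS(=O)(=O)[O-]
Why: Shi epoxidation, in which the dioxirane of the D-fructose-derived ketone delivers oxygen to one face of the trisubstituted alkene through a spiro transition state and should give the R epoxide (the future C15–O bond).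

Step 6
Reactants: 9 (R)-3-(2-bromoethyl)-2,2-dimethyloxirane
Product: 10 (R)-5-bromo-2-methylpent-1-en-3-ol
Conditions: Al(Oi-Pr)3, toluene, 110 °C; dilute HCl work-up
Reagents that add atoms: none
Why: Aluminium alkoxide-promoted isomerisation of a 2,2-dimethyl-3-alkyl epoxide to the allylic alcohol, in which the tertiary C–O bond breaks and a methyl proton is lost while the secondary C–O bond, and with it the R configuration, is kept.

Step 7
Reactants: 10 (R)-5-bromo-2-methylpent-1-en-3-ol
Product: 11 (R)-[(5-bromo-2-methylpent-1-en-3-yl)oxy](tert-butyl)diphenylsilane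
Conditions: TBDPSCl, imidazole, DMF, rt
Reagents that add atoms: tert-butyl(chloro)diphenylsilane CC(C)(C)[Si](Cl)(c1ccccc1)c1ccccc1
Why: Silylation of the secondary allylic alcohol, with the tert-butyldiphenylsilyl ether chosen because it has to survive the aqueous acid of step 19.

Step 8
Reactants: 11 (R)-[(5-bromo-2-methylpent-1-en-3-yl)oxy](tert-butyl)diphenylsilane
Product: 12 (R)-tert-butyl[(5-iodo-2-methylpent-1-en-3-yl)oxy]diphenylsilane
Conditions: NaI, acetone, reflux
Reagents that add atoms: sodium iodide [Na+].[I-]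
Why: Finkelstein exchange (SN2 at the primary carbon, driven by precipitation of NaBr) gives the more reactive alkylating agent without touching the stereocentre.

Step 9
Reactants: 7 bicyclic enone β-keto ester; 12 (R)-tert-butyl[(5-iodo-2-methylpent-1-en-3-yl)oxy]diphenylsilane
Product: 15 diketo ester (trans-decalin; C3=O; C9=O; 8-CO2Me; 4β-Me; 4α-[(3R)-3-(tert-butyldiphenylsilyloxy)-4-methylpent-4-enyl]; 5α-H; 10β-Me), via lithium enolate 13 (not isolated), via dilithium bis-enolate 14 (not isolated)
Conditions: LiN(SiMe3)2 (1.0 equiv), THF, −78 °C; transfer to Li (2.3 equiv), t-BuOH (1.0 equiv), NH3(l)/THF, −78 °C; isoprene; then 12, THF/HMPA, −78 → 0 °C (NH3 allowed to evaporate); aq. NH4Cl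
Reagents that add atoms: none
Why: Dissolving-metal reductive alkylation of an enone (Stork), in which the β-keto ester is stored as its lithium enolate that resists reduction, protonation at C5 trans to the angular methyl should give the trans-fused C3 enolate, and this more nucleophilic ketone enolate is alkylated at C4 from the α face, opposite the axial C10 methyl, so that the chain is α and the C4 methyl β.

Step 10
Reactants: 15 diketo ester
Product: 16 C9 methyl enol ether (C8=C9; 9-OMe; 8-CO2Me; C3 ketone; other groups as in 15)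
Conditions: Cs2CO3, Me2SO4, DMF, 0 °C → rt
Reagents that add atoms: dimethyl sulfate COS(=O)(=O)OC
Why: O-Alkylation of the caesium enolate of the β-keto ester by a hard sulfate electrophile in a dipolar aprotic solvent masks it as a vinylogous carbonate, while carbonate does not enolise the C3 ketone.

Step 11
Reactants: 16 C9 methyl enol ether
Product: 17 C1=C2 enone (3-oxo; other groups as in 16)
Conditions: IBX (2-iodoxybenzoic acid), DMSO, 75 °C
Reagents that add atoms: none
Why: IBX dehydrogenation of a ketone to its enone, which can only place the double bond at C1=C2 because C4 is quaternary.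

Step 12
Reactants: 17 C1=C2 enone
Product: 18 1α,2α-epoxy-3-ketone (other groups as in 16)
Conditions: 30% H2O2, NaOH, MeOH/THF, 0 °C
Reagents that add atoms: hydrogen peroxide OO
Why: Weitz–Scheffer nucleophilic epoxidation, in which hydroperoxide adds to C1 axially from the α face, anti to the C10 methyl, and ring closure gives the 1α,2α-epoxide (new centres C1 and C2).

Step 13
Reactants: 18 1α,2α-epoxy-3-ketone
Product: 20 1α-hydroxy C2=C3 alkene (allylic alcohol; other groups as in 16), via epoxy hydrazone 19 (not isolated)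
Conditions: N2H4·H2O, AcOH (cat.), MeOH, 0 °C → rt
Reagents that add atoms: none
Why: Wharton transposition, in which the epoxy hydrazone fragments with loss of N2, leaving the C1–O bond untouched (1α-OH) and the double bond at C2=C3.

Step 14
Reactants: 20 1α-hydroxy C2=C3 alkene
Product: 21 transposed enone (1-oxo; C2=C3; other groups as in 16)
Conditions: DMP (1,1,1-triacetoxy-1,1-dihydro-1,2-benziodoxol-3(1H)-one), NaHCO3, CH2Cl2, rt
Reagents that add atoms: none
Why: Oxidation of the allylic alcohol by the hypervalent iodine reagent gives the transposed enone, in which C3 is now the β-carbon.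

Step 15
Reactants: 21 transposed enone
Product: 22 3α-(pinacolboryl)-1-ketone (other groups as in 16)
Conditions: B2pin2, CuCl (10 mol %), DPEphos (bis[2-(diphenylphosphino)phenyl] ether, 10 mol %), NaOt-Bu (15 mol %), MeOH (2 equiv), THF, rt
Reagents that add atoms: bis(pinacolato)diboron CC1(C)OB(OC1(C)C)B1OC(C)(C)C(C)(C)O1
Why: Copper-catalysed conjugate borylation of an enone, in which the boryl copper species adds to C3 axially from the α face, anti to the axial 4β-methyl, and should give the 3α-boronate after protonation of the enolate by methanol.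

Step 16
Reactants: 22 3α-(pinacolboryl)-1-ketone
Product: 23 3α-(pinacolboryl)-1α-ol (other groups as in 16)
Conditions: LiBH(s-Bu)3, THF, −78 °C; aq. NH4Cl (no peroxide)
Reagents that add atoms: none
Why: Ketone reduction by a bulky trialkylborohydride, in which the α face of the C1 carbonyl is screened by the syn-axial 3α-boronate so that hydride should enter equatorially from the β face and give the axial 1α-alcohol, with a non-oxidative work-up keeping the C–B bond.

Step 17
Reactants: 23 3α-(pinacolboryl)-1α-ol
Product: 24 1α-(tert-butyldimethylsilyloxy)-3α-(pinacolboryl) compound (other groups as in 16)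
Conditions: TBSOTf, 2,6-lutidine, CH2Cl2, −78 → 0 °C
Reagents that add atoms: tert-butyldimethylsilyl trifluoromethanesulfonate CC(C)(C)[Si](C)(C)OS(=O)(=O)C(F)(F)F
Why: Silylation of the hindered axial alcohol by the silyl triflate caps the C1 oxygen before the aryllithium of step 18, the triflation of step 20 and the acylpalladium intermediate of step 21.

Step 18
Reactants: 24 1α-(tert-butyldimethylsilyloxy)-3α-(pinacolboryl) compound
Product: 26 3β-chloride (1α-OTBS; C9 methyl enol ether; other groups as in 16), via lithium aryl boronate complex 25 (not isolated)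
Conditions: 3,5-(CF3)2C6H3Br, n-BuLi, THF, −78 °C; then 24, −78 °C; then trichloroisocyanuric acid, THF/MeCN, −78 °C → rt
Reagents that add atoms: trichloroisocyanuric acid ClN1C(=O)N(Cl)C(=O)N(Cl)C1=O
Why: Stereoinvertive halogenation of a secondary boronic ester, in which the aryllithium forms the boronate complex and electrophilic chlorine attacks its C–B bond from the rear (SE2 with inversion), turning the axial 3α-boronate into the equatorial 3β-chloride.

Step 19
Reactants: 26 3β-chloride
Product: 27 β-keto ester (C9=O; 8-CO2Me; 3β-Cl; 1α-OTBS; chain OTBDPS)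
Conditions: 1 M HCl, THF, rt → 40 °C
Reagents that add atoms: water O
Why: Acid hydrolysis of the vinylogous carbonate (C-protonation at C8, addition of water at C9, loss of methanol) returns the β-keto ester, while the hindered silyl ethers and the secondary chloride are expected to persist.

Step 20
Reactants: 27 β-keto ester
Product: 28 C9 enol triflate (C8=C9; 8-CO2Me; other groups as in 27)
Conditions: Tf2O, i-Pr2NEt, CH2Cl2, −78 → 0 °C
Reagents that add atoms: trifluoromethanesulfonic anhydride O=S(=O)(OS(=O)(=O)C(F)(F)F)C(F)(F)F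
Why: O-Triflation of the β-keto ester enol gives the vinyl triflate and removes the C8 stereocentre.

Step 21
Reactants: 28 C9 enol triflate
Product: 29 C9-formyl C8=C9 enoate (9-CHO; 8-CO2Me; other groups as in 27)
Conditions: Pd(OAc)2 (10 mol %), dppp (1,3-bis(diphenylphosphino)propane, 10 mol %), CO (1 atm), Et3SiH, Et3N, DMF, 70 °C
Reagents that add atoms: carbon monoxide [C-]#[O+]
Why: Palladium-catalysed reductive carbonylation (formylation) of a vinyl triflate, in which oxidative addition of zerovalent palladium, CO insertion and hydride transfer from the silane to the acylpalladium species install C11 as the aldehyde.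

Step 22
Reactants: 29 C9-formyl C8=C9 enoate
Product: 31 9β-formyl C7=C8 enoate (9α-H; bis-silyl ether of the target), via trimethylsilyl dienol ether 30 (not isolated)
Conditions: TMSOTf, Et3N, CH2Cl2, −78 → 0 °C; then MeOH, AcOH, −40 → 0 °C
Reagents that add atoms: none
Why: Deconjugation through a dienol ether, in which soft enolisation removes a γ-hydrogen at C7 and kinetic protonation of the silyl dienol ether at the α-carbon C9 gives the β,γ-unsaturated aldehyde with C7=C8 conjugated to the ester; C9 is epimerisable and should settle as the equatorial 9β-aldehyde because a 9α-formyl group would be syn-diaxial to the 1α-silyloxy group.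

Step 23
Reactants: 31 9β-formyl C7=C8 enoate (bis-silyl ether)
Product: 32 CNP0159496.2
Conditions: HF·pyridine, pyridine, THF, 0 °C → rt
Reagents that add atoms: none
Why: Fluoride-mediated cleavage of both silyl ethers under non-basic conditions, which should leave the epimerisable C9 centre and the β,γ-unsaturation alone.

**Compound list**

1 | 2-methylcyclopentane-1,3-dione | CC1C(=O)CCC1=O | starting material
2 | ethyl vinyl ketone (pent-1-en-3-one) | CCC(=O)C=C | starting material
3 | 2-methyl-2-(3-oxopentyl)cyclopentane-1,3-dione | CCC(=O)CCC1(C)C(=O)CCC1=O | intermediate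
4 | (7aS)-4,7a-dimethyl-2,3,7,7a-tetrahydro-1H-indene-1,5(6H)-dione (C3 enone with C4 methyl; C9 ketone; C10 methyl) | O=C1CC[C@]2(C)C(=O)CCC2=C1C | intermediate
5 | glycine methyl ester hydrochloride | COC(=O)CN.Cl | starting material
6 | methyl diazoacetate | COC(=O)C=[N+]=[N-] | intermediate
7 | methyl (8aS)-5,8a-dimethyl-1,6-dioxo-1,2,3,4,6,7,8,8a-octahydronaphthalene-2-carboxylate (C3 enone; C9 ketone; C8 ester; C8 drawn as one epimer) | O=C1CC[C@]2(C)C(=O)[C@@H](C(=O)OC)CCC2=C1C | intermediate
8 | 5-bromo-2-methylpent-2-ene | CC(C)=CCCBr | starting material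
9 | (R)-3-(2-bromoethyl)-2,2-dimethyloxirane | BrCC[C@H]1OC1(C)C | intermediate
10 | (R)-5-bromo-2-methylpent-1-en-3-ol | C=C(C)[C@H](O)CCBr | intermediate
11 | (R)-[(5-bromo-2-methylpent-1-en-3-yl)oxy](tert-butyl)diphenylsilane | C=C(C)[C@H](O[Si](c1ccccc1)(c1ccccc1)C(C)(C)C)CCBr | intermediate
12 | (R)-tert-butyl[(5-iodo-2-methylpent-1-en-3-yl)oxy]diphenylsilane | C=C(C)[C@H](O[Si](c1ccccc1)(c1ccccc1)C(C)(C)C)CCI | intermediate
13 | lithium enolate of 7 at the β-keto ester (formed in the flask) | [Li+].O=C1CC[C@]2(C)C([O-])=C(C(=O)OC)CCC2=C1C | intermediate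
14 | dilithium bis-enolate: C3/C4 enolate with 5α-H plus C8/C9 β-keto ester enolate (formed in the flask) | [Li+].[Li+].CC1=C([O-])CC[C@]2(C)C([O-])=C(C(=O)OC)CC[C@@H]12 | intermediate
15 | trans-decalin diketo ester: C3 and C9 ketones, 8-CO2Me, 4β-Me, 4α-[(3R)-3-(tert-butyldiphenylsilyloxy)-4-methylpent-4-enyl], 5α-H, 10β-Me | C=C(C)[C@H](O[Si](c3ccccc3)(c3ccccc3)C(C)(C)C)CC[C@]1(C)C(=O)CC[C@]2(C)C(=O)[C@@H](C(=O)OC)CC[C@@H]12 | intermediate
16 | C9 methyl enol ether of 15 (C8=C9, 9-OMe, 8-CO2Me; C3 ketone) | C=C(C)[C@H](O[Si](c3ccccc3)(c3ccccc3)C(C)(C)C)CC[C@]1(C)C(=O)CC[C@]2(C)C(OC)=C(C(=O)OC)CC[C@@H]12 | intermediate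
17 | C1=C2 enone (3-oxo) with C9 methyl enol ether | C=C(C)[C@H](O[Si](c3ccccc3)(c3ccccc3)C(C)(C)C)CC[C@]1(C)C(=O)C=C[C@]2(C)C(OC)=C(C(=O)OC)CC[C@@H]12 | intermediate
18 | 1α,2α-epoxy-3-ketone | C=C(C)[C@H](O[Si](c3ccccc3)(c3ccccc3)C(C)(C)C)CC[C@]1(C)C(=O)[C@@H]4O[C@@H]4[C@]2(C)C(OC)=C(C(=O)OC)CC[C@@H]12 | intermediate
19 | C3 hydrazone of 18 (formed in the flask; C=N geometry not fixed) | C=C(C)[C@H](O[Si](c3ccccc3)(c3ccccc3)C(C)(C)C)CC[C@]1(C)C(=NN)[C@@H]4O[C@@H]4[C@]2(C)C(OC)=C(C(=O)OC)CC[C@@H]12 | intermediate
20 | 1α-hydroxy C2=C3 allylic alcohol | C=C(C)[C@H](O[Si](c3ccccc3)(c3ccccc3)C(C)(C)C)CC[C@]1(C)C=C[C@H](O)[C@]2(C)C(OC)=C(C(=O)OC)CC[C@@H]12 | intermediate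
21 | transposed enone (1-oxo, C2=C3) | C=C(C)[C@H](O[Si](c3ccccc3)(c3ccccc3)C(C)(C)C)CC[C@]1(C)C=CC(=O)[C@]2(C)C(OC)=C(C(=O)OC)CC[C@@H]12 | intermediate
22 | 3α-(pinacolboryl)-1-ketone | C=C(C)[C@H](O[Si](c3ccccc3)(c3ccccc3)C(C)(C)C)CC[C@]1(C)[C@H](B4OC(C)(C)C(C)(C)O4)CC(=O)[C@]2(C)C(OC)=C(C(=O)OC)CC[C@@H]12 | intermediate
23 | 3α-(pinacolboryl)-1α-ol | C=C(C)[C@H](O[Si](c3ccccc3)(c3ccccc3)C(C)(C)C)CC[C@]1(C)[C@H](B4OC(C)(C)C(C)(C)O4)C[C@H](O)[C@]2(C)C(OC)=C(C(=O)OC)CC[C@@H]12 | intermediate
24 | 1α-(tert-butyldimethylsilyloxy)-3α-(pinacolboryl) compound | C=C(C)[C@H](O[Si](c3ccccc3)(c3ccccc3)C(C)(C)C)CC[C@]1(C)[C@H](B4OC(C)(C)C(C)(C)O4)C[C@H](O[Si](C)(C)C(C)(C)C)[C@]2(C)C(OC)=C(C(=O)OC)CC[C@@H]12 | intermediate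
25 | lithium [3,5-bis(trifluoromethyl)phenyl] boronate complex of 24 (formed in the flask) | [Li+].C=C(C)[C@H](O[Si](c3ccccc3)(c3ccccc3)C(C)(C)C)CC[C@]1(C)[C@H]([B-]4(c5cc(C(F)(F)F)cc(C(F)(F)F)c5)OC(C)(C)C(C)(C)O4)C[C@H](O[Si](C)(C)C(C)(C)C)[C@]2(C)C(OC)=C(C(=O)OC)CC[C@@H]12 | intermediate
26 | 3β-chloride with 1α-OTBS and C9 methyl enol ether | C=C(C)[C@H](O[Si](c3ccccc3)(c3ccccc3)C(C)(C)C)CC[C@]1(C)[C@@H](Cl)C[C@H](O[Si](C)(C)C(C)(C)C)[C@]2(C)C(OC)=C(C(=O)OC)CC[C@@H]12 | intermediate
27 | 3β-chloro β-keto ester (C9 ketone, 8-CO2Me; C8 drawn as one epimer) | C=C(C)[C@H](O[Si](c3ccccc3)(c3ccccc3)C(C)(C)C)CC[C@]1(C)[C@@H](Cl)C[C@H](O[Si](C)(C)C(C)(C)C)[C@]2(C)C(=O)[C@@H](C(=O)OC)CC[C@@H]12 | intermediate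
28 | C9 enol triflate (C8=C9) | C=C(C)[C@H](O[Si](c3ccccc3)(c3ccccc3)C(C)(C)C)CC[C@]1(C)[C@@H](Cl)C[C@H](O[Si](C)(C)C(C)(C)C)[C@]2(C)C(OS(=O)(=O)C(F)(F)F)=C(C(=O)OC)CC[C@@H]12 | intermediate
29 | C9-formyl C8=C9 enoate | C=C(C)[C@H](O[Si](c3ccccc3)(c3ccccc3)C(C)(C)C)CC[C@]1(C)[C@@H](Cl)C[C@H](O[Si](C)(C)C(C)(C)C)[C@]2(C)C(C=O)=C(C(=O)OC)CC[C@@H]12 | intermediate
30 | trimethylsilyl dienol ether (C9=C11–OTMS, C7=C8; formed in the flask; enol ether geometry not fixed) | C=C(C)[C@H](O[Si](c3ccccc3)(c3ccccc3)C(C)(C)C)CC[C@]1(C)[C@@H](Cl)C[C@H](O[Si](C)(C)C(C)(C)C)[C@]2(C)C(=CO[Si](C)(C)C)C(C(=O)OC)=CC[C@@H]12 | intermediate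
31 | 1-O-TBS, 15-O-TBDPS ether of the target (9β-CHO, 9α-H, C7=C8) | C=C(C)[C@H](O[Si](c3ccccc3)(c3ccccc3)C(C)(C)C)CC[C@]1(C)[C@@H](Cl)C[C@H](O[Si](C)(C)C(C)(C)C)[C@]2(C)[C@@H](C=O)C(C(=O)OC)=CC[C@@H]12 | intermediate
32 | CNP0159496.2 | C=C(C)[C@H](O)CC[C@]1(C)[C@@H](Cl)C[C@H](O)[C@]2(C)[C@@H](C=O)C(C(=O)OC)=CC[C@@H]12 | target

**Step count and risks**

Total step count: 23. Longest linear sequence: 19 steps (steps 5–8 followed by steps 9–23, from 5-bromo-2-methylpent-2-ene). The bicyclic core from 2-methylcyclopentane-1,3-dione (steps 1, 2 and 4) joins this line at step 9, and step 3 is a one-step side branch that supplies the diazo ester.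

Steps most likely to fail:

Step 9. Carbon–carbon bond formation at the congested C4 enolate carbon with an unactivated primary iodide may be slower than proton transfer (return of the unalkylated 4-H ketone) or than alkylation of the β-keto ester enolate at C8 or oxygen. Fallback: setting out from 7, the same reduction is quenched with allyl bromide, an activated electrophile for which alkylation of this enolate class at a quaternary carbon is routine, to give the 4α-allyl diketo ester F1. O-Methylation as in step 10 gives the allyl enol ether F2. Hydroboration of the terminal alkene with 9-BBN and oxidation with NaBO3 give the primary C15 alcohol F3, and oxidation with DMP gives the aldehyde F4. An aldehyde-selective Nozaki–Hiyama–Kishi coupling with 2-bromopropene (CrCl2, NiCl2 cat., chiral sulfonamide ligand) sets C15 and gives the 15R allylic alcohol F5. Silylation with TBDPSCl and imidazole returns to the route at 16.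

Step 18. Rear-side approach of the chlorine electrophile to C3 is impeded by the adjacent quaternary C4, so single-electron oxidation of the boronate complex (with loss of stereochemical fidelity), elimination, or chlorination of the isopropenyl and enol ether double bonds may take over. Fallback: setting out from 24, transesterification with 2-methoxy-1,3,2-benzodioxaborole (cat. TfOH) gives the catechol boronic ester F6, and a radical chain chlorine-atom transfer from PhSO2Cl (di-tert-butyl hyponitrite as initiator) converts it into 26, where the route is rejoined. In this variant C3 is a radical, and the chlorine donor should approach the β face because the α face is screened by the syn-axial 1α-silyloxy group, which again leads to the equatorial chloride.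

Step 21. Insertion of CO at the crowded C9–palladium bond may lag behind hydride transfer, so that reduction of the triflate to the C9–H enoate competes with formylation. Fallback: setting out from 28, palladium-catalysed thiocarbonylation (Pd(OAc)2, dppp, CO, EtSH, Et3N) gives the C11 S-ethyl thioester F7 with no hydride donor present during the insertion, and Fukuyama reduction (Et3SiH, Pd/C, acetone) then gives the aldehyde 29, where the route is rejoined.

Further compounds
F1 | step 9 | 4α-allyl diketo ester (trans-decalin; 4β-Me; 5α-H; 10β-Me; C3 and C9 ketones; 8-CO2Me) | C=CC[C@]1(C)C(=O)CC[C@]2(C)C(=O)[C@@H](C(=O)OC)CC[C@@H]12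
F2 | step 9 | C9 methyl enol ether of F1 | C=CC[C@]1(C)C(=O)CC[C@]2(C)C(OC)=C(C(=O)OC)CC[C@@H]12
F3 | step 9 | 4α-(3-hydroxypropyl) compound (C15 primary alcohol) | OCCC[C@]1(C)C(=O)CC[C@]2(C)C(OC)=C(C(=O)OC)CC[C@@H]12
F4 | step 9 | 4α-(3-oxopropyl) compound (C15 aldehyde) | O=CCC[C@]1(C)C(=O)CC[C@]2(C)C(OC)=C(C(=O)OC)CC[C@@H]12
F5 | step 9 | (15R)-allylic alcohol (desilyl 16) | C=C(C)[C@H](O)CC[C@]1(C)C(=O)CC[C@]2(C)C(OC)=C(C(=O)OC)CC[C@@H]12
F6 | step 18 | 3α-(1,3,2-benzodioxaborol-2-yl) analogue of 24 | C=C(C)[C@H](O[Si](c3ccccc3)(c3ccccc3)C(C)(C)C)CC[C@]1(C)[C@H](B4Oc5ccccc5O4)C[C@H](O[Si](C)(C)C(C)(C)C)[C@]2(C)C(OC)=C(C(=O)OC)CC[C@@H]12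
F7 | step 21 | C11 S-ethyl thioester (C8=C9; 8-CO2Me) | C=C(C)[C@H](O[Si](c3ccccc3)(c3ccccc3)C(C)(C)C)CC[C@]1(C)[C@@H](Cl)C[C@H](O[Si](C)(C)C(C)(C)C)[C@]2(C)C(C(=O)SCC)=C(C(=O)OC)CC[C@@H]12
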